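The tetrahydropyran (O1, C2 carrying the arylethyl chain, C4–OH, C6–aryl) is cut at the exocyclic C2–CH2 bond. The route exploits the 1,3-relationship of the oxygens on C2 and C4: O1–C2–C3–C4(O) is a latent vinylogous ester. An (S)-6-aryl-4-methoxy-5,6-dihydropyran-2-one, whose C6 is set by a catalytic asymmetric vinylogous aldol reaction, takes up a 2-arylethylcerium reagent at its lactone carbonyl C2; acid then transposes the carbonyl to C4. One operation thus joins both halves and gives a 2,6-disubstituted dihydropyran-4-one, in which C2 and C4 are subsequently set by two hydride additions under substrate control from C6.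

Key step: step 6

Remarks on the chemistry:
- Ring numbering throughout follows the target (O1, C2 arylethyl-bearing, C3, C4, C5, C6 aryl-bearing), and the compound names use the same locants. Ring A is the 3,4-dioxygenated 5-methoxyphenyl ring on C6; ring B is the 4-oxygenated 3-methoxyphenyl ring of the chain.
- Assumption: Ti(OiPr)4/(S)-BINOL is taken to direct the dienolate to the Si face of aldehyde 2. If the sense of induction is the opposite, (R)-BINOL is used in step 3 and nothing else changes.
- Compounds 1, 3 and 7 are taken as commercial.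

Step 1
Reactants: 1 5-hydroxyvanillin (3,4-dihydroxy-5-methoxybenzaldehyde)
Product: 2 3,4-bis(benzyloxy)-5-methoxybenzaldehyde
Conditions: BnBr (2.4 equiv), K2CO3, DMF, 60 °C
Reagents that add atoms: benzyl bromide, BrCc1ccccc1
Why: Williamson ether synthesis, in which both phenoxides are benzylated by SN2 displacement while the aldehyde is untouched; benzyl ethers are chosen because they should survive the organometallic, acidic and hydride steps and leave together in the last step.

Step 2
Reactants: 3 methyl (E)-3-methoxybut-2-enoate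
Product: 4 Brassard's diene, (E)-1,3-dimethoxy-1-(trimethylsilyloxy)buta-1,3-diene
Conditions: LiN(i-Pr)2, THF, −78 °C; Me3SiCl, −78 °C to rt; distillation
Reagents that add atoms: chlorotrimethylsilane, C[Si](C)(C)Cl
Why: γ-Deprotonation of the β-methoxy enoate gives the extended lithium dienolate, which is silylated on oxygen to the silyl ketene acetal (standard enolate O-silylation).

Step 3
Reactants: 2 3,4-bis(benzyloxy)-5-methoxybenzaldehyde; 4 Brassard's diene
Product: 6 (S)-6-[3,4-bis(benzyloxy)-5-methoxyphenyl]-4-methoxy-5,6-dihydro-2H-pyran-2-one, via silyl aldol adduct 5 (not isolated)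
Conditions: Ti(OiPr)4 (20 mol%), (S)-BINOL (20 mol%), 4 Å molecular sieves, THF, −78 °C to rt; then CF3CO2H (0.5 equiv), CH2Cl2, 0 °C, short contact, NaHCO3 work-up
Reagents that add atoms: none
Why: Titanium–BINOL-catalysed vinylogous Mukaiyama aldol reaction (formal hetero-Diels–Alder reaction of Brassard's diene), in which the γ-carbon of 4 adds to the Si face of the aldehyde inside the chiral titanium complex and sets C6 as S under catalyst control; acid then desilylates 5 and closes the lactone, because the E enoate holds ester and carbinol chain cis (any Z isomer should equilibrate under the acid).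

Step 4
Reactants: 7 homovanillyl alcohol (4-(2-hydroxyethyl)-2-methoxyphenol)
Product: 8 2-[4-(benzyloxy)-3-methoxyphenyl]ethanol
Conditions: BnBr (1.05 equiv), K2CO3, acetone, reflux
Reagents that add atoms: benzyl bromide, BrCc1ccccc1
Why: Chemoselective Williamson etherification, since K2CO3 deprotonates only the phenol and the primary alcohol stays free.

Step 5
Reactants: 8 2-[4-(benzyloxy)-3-methoxyphenyl]ethanol
Product: 9 1-(benzyloxy)-4-(2-bromoethyl)-2-methoxybenzene
Conditions: CBr4, PPh3, CH2Cl2, 0 °C to rt
Reagents that add atoms: carbon tetrabromide, BrC(Br)(Br)Br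
Why: Appel reaction, in which the alcohol is activated as an alkoxyphosphonium ion and displaced by bromide in an SN2 step; the aryl ethers are inert.

Step 6
Reactants: 6 (S)-6-[3,4-bis(benzyloxy)-5-methoxyphenyl]-4-methoxy-5,6-dihydro-2H-pyran-2-one; 9 1-(benzyloxy)-4-(2-bromoethyl)-2-methoxybenzene (1.3 equiv)
Product: 13 (S)-6-[3,4-bis(benzyloxy)-5-methoxyphenyl]-2-{2-[4-(benzyloxy)-3-methoxyphenyl]ethyl}-5,6-dihydro-4H-pyran-4-one, via Grignard reagent 10 (not isolated), via organocerium reagent 11 (not isolated), via lactol 12 (not isolated)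
Conditions: 9, Mg, THF, rt; CeCl3 (anhydrous), THF, −78 °C; then 6, THF, −78 °C; then 1 M HCl (aq), 0 °C to rt
Reagents that add atoms: water, O
Why: The organocerium reagent 11, strongly nucleophilic but barely basic, adds 1,2 to the lactone carbonyl C2 of the cyclic vinylogous carbonate 6, and the cyclic tetrahedral alkoxide should persist at −78 °C, which holds back a second addition; on acidification lactol 12 loses water to a 4-methoxy-stabilised oxocarbenium ion, water adds at C4 and methanol leaves, so that the carbonyl moves from C2 to C4 as the C2–CH2 bond is installed. The closest known reaction type is the Stork–Danheiser alkylative carbonyl transposition of β-alkoxy enones, here run on the carbonyl of a 4-alkoxy-5,6-dihydropyran-2-one and combined with the usual single addition of organometallic reagents to δ-lactones. No ring is closed, because the pyran ring of 6 is carried through; should the tetrahedral intermediate open, the C6 hydroxyl recloses on the C2 ketone by a 6-exo-trig hemiketalisation that leads to the same product. No stereocenter is formed (C2 becomes sp2), and C6, which takes no part, keeps its configuration. The step needs carbonyl addition to win over deprotonation at C5 (which would open the ring by β-elimination of the carboxylate) and over double addition; the cerium reagent, the low temperature and the cold acidic quench should secure this, and the transposition can only end at C4 because that is the carbon that carries the methoxy leaving group.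

Step 7
Reactants: 13 (S)-6-[3,4-bis(benzyloxy)-5-methoxyphenyl]-2-{2-[4-(benzyloxy)-3-methoxyphenyl]ethyl}-5,6-dihydro-4H-pyran-4-one
Product: 14 (2S,6S)-2-{2-[4-(benzyloxy)-3-methoxyphenyl]ethyl}-6-[3,4-bis(benzyloxy)-5-methoxyphenyl]tetrahydro-4H-pyran-4-one (2,6-cis)
Conditions: LiBH(s-Bu)3 (L-Selectride, 1.2 equiv), THF, −78 °C; then H2O
Reagents that add atoms: none
Why: Conjugate reduction of a vinylogous ester by a bulky trialkylborohydride, in which hydride adds to C2 along the axial trajectory of the half-chair that has the C6 aryl group pseudoequatorial, so that the arylethyl chain becomes equatorial and C2 is set S, cis to C6, under substrate control; the lithium enolate is protonated on quench.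

Step 8
Reactants: 14 (2S,6S)-2-{2-[4-(benzyloxy)-3-methoxyphenyl]ethyl}-6-[3,4-bis(benzyloxy)-5-methoxyphenyl]tetrahydro-4H-pyran-4-one
Product: 15 (2S,4S,6S)-2-{2-[4-(benzyloxy)-3-methoxyphenyl]ethyl}-6-[3,4-bis(benzyloxy)-5-methoxyphenyl]tetrahydro-2H-pyran-4-ol (4-OH axial, trans to both substituents)
Conditions: LiBH(s-Bu)3 (L-Selectride, 1.5 equiv), THF, −78 °C; then H2O
Reagents that add atoms: none
Why: Diastereoselective ketone reduction, in which the bulky hydride attacks C4 of the chair (C2 and C6 substituents equatorial) from the equatorial side, away from the axial hydrogens on C2 and C6, and should give the axial 4S alcohol under substrate control.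

Step 9
Reactants: 15 (2S,4S,6S)-2-{2-[4-(benzyloxy)-3-methoxyphenyl]ethyl}-6-[3,4-bis(benzyloxy)-5-methoxyphenyl]tetrahydro-2H-pyran-4-ol
Product: 16 (2S,4S,6S)-2-[2-(4-hydroxy-3-methoxyphenyl)ethyl]-6-(3,4-dihydroxy-5-methoxyphenyl)tetrahydro-2H-pyran-4-ol (target)
Conditions: H2 (1 atm), Pd/C (10 wt% Pd on carbon), EtOAc/MeOH, rt; filtration under argon
Reagents that add atoms: none
Why: Hydrogenolysis of the three aryl benzyl ethers under neutral conditions that suit the air-sensitive catechol; the ring C6–O bond, a hindered secondary benzylic dialkyl ether, should be cleaved far more slowly, and no stereocenter is touched.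

Compound list
1 | 5-hydroxyvanillin (3,4-dihydroxy-5-methoxybenzaldehyde) | COc1cc(C=O)cc(O)c1O | starting material
2 | 3,4-bis(benzyloxy)-5-methoxybenzaldehyde | COc1cc(C=O)cc(OCc2ccccc2)c1OCc1ccccc1 | intermediate
3 | methyl (E)-3-methoxybut-2-enoate | COC(=O)/C=C(\C)OC | starting material
4 | Brassard's diene, (E)-1,3-dimethoxy-1-(trimethylsilyloxy)buta-1,3-diene | C=C(OC)/C=C(\OC)O[Si](C)(C)C | intermediate
5 | methyl (2E,5S)-5-[3,4-bis(benzyloxy)-5-methoxyphenyl]-3-methoxy-5-(trimethylsilyloxy)pent-2-enoate (silyl aldol adduct, formed in the flask) | COC(=O)/C=C(OC)\C[C@@H](c1cc(OCc2ccccc2)c(OCc2ccccc2)c(OC)c1)O[Si](C)(C)C | intermediate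
6 | (S)-6-[3,4-bis(benzyloxy)-5-methoxyphenyl]-4-methoxy-5,6-dihydro-2H-pyran-2-one | O=C1C=C(OC)C[C@@H](c2cc(OCc3ccccc3)c(OCc3ccccc3)c(OC)c2)O1 | intermediate
7 | homovanillyl alcohol, 4-(2-hydroxyethyl)-2-methoxyphenol | COc1cc(CCO)ccc1O | starting material
8 | 2-[4-(benzyloxy)-3-methoxyphenyl]ethanol | COc1cc(CCO)ccc1OCc1ccccc1 | intermediate
9 | 1-(benzyloxy)-4-(2-bromoethyl)-2-methoxybenzene | COc1cc(CCBr)ccc1OCc1ccccc1 | intermediate
10 | 2-[4-(benzyloxy)-3-methoxyphenyl]ethylmagnesium bromide (Grignard reagent, formed in the flask) | COc1cc(CC[Mg]Br)ccc1OCc1ccccc1 | intermediate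
11 | {2-[4-(benzyloxy)-3-methoxyphenyl]ethyl}cerium dichloride (organocerium reagent, formed in the flask) | COc1cc(CC[Ce](Cl)Cl)ccc1OCc1ccccc1 | intermediate
12 | (6S)-6-[3,4-bis(benzyloxy)-5-methoxyphenyl]-2-{2-[4-(benzyloxy)-3-methoxyphenyl]ethyl}-4-methoxy-5,6-dihydro-2H-pyran-2-ol (lactol, both C2 epimers, formed in the flask) | COc1cc(CCC2(O)C=C(OC)C[C@@H](c3cc(OCc4ccccc4)c(OCc4ccccc4)c(OC)c3)O2)ccc1OCc1ccccc1 | intermediate
13 | (S)-6-[3,4-bis(benzyloxy)-5-methoxyphenyl]-2-{2-[4-(benzyloxy)-3-methoxyphenyl]ethyl}-5,6-dihydro-4H-pyran-4-one | COc1cc(CCC2=CC(=O)C[C@@H](c3cc(OCc4ccccc4)c(OCc4ccccc4)c(OC)c3)O2)ccc1OCc1ccccc1 | intermediate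
14 | (2S,6S)-2-{2-[4-(benzyloxy)-3-methoxyphenyl]ethyl}-6-[3,4-bis(benzyloxy)-5-methoxyphenyl]tetrahydro-4H-pyran-4-one | COc1cc(CC[C@H]2CC(=O)C[C@@H](c3cc(OCc4ccccc4)c(OCc4ccccc4)c(OC)c3)O2)ccc1OCc1ccccc1 | intermediate
15 | (2S,4S,6S)-2-{2-[4-(benzyloxy)-3-methoxyphenyl]ethyl}-6-[3,4-bis(benzyloxy)-5-methoxyphenyl]tetrahydro-2H-pyran-4-ol | COc1cc(CC[C@H]2C[C@H](O)C[C@@H](c3cc(OCc4ccccc4)c(OCc4ccccc4)c(OC)c3)O2)ccc1OCc1ccccc1 | intermediate
16 | (2S,4S,6S)-2-[2-(4-hydroxy-3-methoxyphenyl)ethyl]-6-(3,4-dihydroxy-5-methoxyphenyl)tetrahydro-2H-pyran-4-ol | COc1cc(CC[C@H]2C[C@H](O)C[C@@H](c3cc(O)c(O)c(OC)c3)O2)ccc1O | target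

Total step count: 9. Longest linear sequence: 6 steps (steps 1, 3, 6, 7, 8, 9, from 5-hydroxyvanillin).

Steps most likely to fail

Step 6 (key step). What may go wrong: deprotonation of 6 at C5 by the organometallic reagent with ring opening by β-elimination of the carboxylate, or early collapse of the tetrahedral intermediate followed by a second addition. The fallback replaces the lactone by an open-chain acyl donor that cannot over-add. Setting out from 6, aminolysis with the aluminium amide made from MeNH(OMe)·HCl and AlMe3 (CH2Cl2, 0 °C to rt) should open the lactone to the Weinreb amide (2E,5S)-5-[3,4-bis(benzyloxy)-5-methoxyphenyl]-5-hydroxy-N,3-dimethoxy-N-methylpent-2-enamide F1. Grignard reagent 10 (2.5 equiv, the first one consumed by the hydroxyl; THF, 0 °C) should then give, through the chelated tetrahedral intermediate, the hydroxy enone (4E,7S)-7-[3,4-bis(benzyloxy)-5-methoxyphenyl]-1-[4-(benzyloxy)-3-methoxyphenyl]-7-hydroxy-5-methoxyhept-4-en-3-one F2. Catalytic TsOH in wet THF should close the C6 hydroxyl onto the C2 ketone and expel water and methanol, which gives 13, where the route is rejoined.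

Step 3. What may go wrong: sluggish addition of the moderately nucleophilic diene 4 to the electron-rich aldehyde 2, or insufficient facial discrimination. The fallback builds the lactone stepwise with a more nucleophilic dienolate equivalent and forms the enol ether afterwards. Setting out from 2, the Ti(OiPr)4/(S)-BINOL-catalysed vinylogous Mukaiyama aldol reaction with commercial Chan's diene, 1-methoxy-1,3-bis(trimethylsilyloxy)buta-1,3-diene (THF, −78 °C to rt), should give methyl (5S)-5-[3,4-bis(benzyloxy)-5-methoxyphenyl]-3,5-bis(trimethylsilyloxy)pent-2-enoate F3. Brief CF3CO2H treatment should desilylate it to methyl (S)-5-[3,4-bis(benzyloxy)-5-methoxyphenyl]-5-hydroxy-3-oxopentanoate F4. K2CO3 in MeOH should lactonise F4 to (S)-6-[3,4-bis(benzyloxy)-5-methoxyphenyl]dihydro-2H-pyran-2,4(3H)-dione F5, and Me2SO4 with K2CO3 in acetone should methylate the C4 enol oxygen to give 6, where the route is rejoined. Recrystallisation of F5 or 6 could raise the enantiomeric purity if needed.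

Step 7. What may go wrong: hydride attack at the carbonyl instead of the hindered, fully substituted β-carbon C2, or ring opening of the β-alkoxy enolate. The fallback sets C2 by heterogeneous hydrogenation and moves the deprotection forward. Setting out from 13, H2 (1 atm) over Pd/C in EtOAc/MeOH should add hydrogen syn to the C2=C3 bond from the ring face anti to the C6 aryl group (2,6-cis) and cleave the three benzyl ethers in the same flask. This should give (2S,6S)-2-[2-(4-hydroxy-3-methoxyphenyl)ethyl]-6-(3,4-dihydroxy-5-methoxyphenyl)tetrahydro-4H-pyran-4-one F6. Excess LiBH(s-Bu)3 (5 equiv, three of them consumed by the phenols; THF, −78 °C; non-oxidative work-up) should then reduce F6 from the equatorial side and give 16 directly, so that this fallback passes by 14 and 15 and comes back at 16.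

Further compounds
F1 | step 6 | (2E,5S)-5-[3,4-bis(benzyloxy)-5-methoxyphenyl]-5-hydroxy-N,3-dimethoxy-N-methylpent-2-enamide | CON(C)C(=O)/C=C(OC)\C[C@@H](c1cc(OCc2ccccc2)c(OCc2ccccc2)c(OC)c1)O
F2 | step 6 | (4E,7S)-7-[3,4-bis(benzyloxy)-5-methoxyphenyl]-1-[4-(benzyloxy)-3-methoxyphenyl]-7-hydroxy-5-methoxyhept-4-en-3-one | COc1cc(CCC(=O)/C=C(OC)\C[C@@H](c2cc(OCc3ccccc3)c(OCc3ccccc3)c(OC)c2)O)ccc1OCc1ccccc1
F3 | step 3 | methyl (5S)-5-[3,4-bis(benzyloxy)-5-methoxyphenyl]-3,5-bis(trimethylsilyloxy)pent-2-enoate (enol ether geometry not defined) | COC(=O)C=C(O[Si](C)(C)C)C[C@@H](c1cc(OCc2ccccc2)c(OCc2ccccc2)c(OC)c1)O[Si](C)(C)C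
F4 | step 3 | methyl (S)-5-[3,4-bis(benzyloxy)-5-methoxyphenyl]-5-hydroxy-3-oxopentanoate | COC(=O)CC(=O)C[C@@H](c1cc(OCc2ccccc2)c(OCc2ccccc2)c(OC)c1)O
F5 | step 3 | (S)-6-[3,4-bis(benzyloxy)-5-methoxyphenyl]dihydro-2H-pyran-2,4(3H)-dione | O=C1CC(=O)C[C@@H](c2cc(OCc3ccccc3)c(OCc3ccccc3)c(OC)c2)O1
F6 | step 7 | (2S,6S)-2-[2-(4-hydroxy-3-methoxyphenyl)ethyl]-6-(3,4-dihydroxy-5-methoxyphenyl)tetrahydro-4H-pyran-4-one | COc1cc(CC[C@H]2CC(=O)C[C@@H](c3cc(O)c(O)c(OC)c3)O2)ccc1O
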